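## Retrosynthetic overview

1. C10=C11, the last bond made: Julia–Kocienski union of a bicyclic C1–C10 enal with a C11–C16 phenyltetrazolyl sulfone.
2. C6–C7: γ-selective (vinylogous Mukaiyama) capture of a bicyclic peroxycarbenium ion by the silyl dienol ether of prenal. Axial attack sets C6.
3. Both rings close in one flask from an acyclic hydroxy dienoate. O3/MeOH gives a hydroperoxyketal, a peroxy-Michael addition closes the 1,2-dioxane first, and lactonisation closes the γ-lactone second. C3 follows from C4.
4. C4–C5: catalytic asymmetric methallylboration of methyl (E)-4-oxopent-2-enoate sets C4, the only reagent-controlled stereocentre. No protecting groups are used.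

Assumption: plakortolide numbering is used (C1 lactone C=O, C3 peroxy methine, C4 lactone carbinol carbon, C6 peroxy quaternary carbon, C7–C16 side chain; target = 3S,4S,6R); in step 2 the (S)-diol is assumed to deliver methallyl to the Si face by analogy with aryl and alkenyl methyl ketones, and the equally available (R)-diol is used if that analogy runs the other way.

## Route

Step 1
Reactants: 1 2-methylallylmagnesium chloride; 2 triisopropyl borate
Product: 4 diisopropyl (2-methylallyl)boronate, via chloromagnesium ate complex 3 (not isolated)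
Conditions: Et2O/THF, −78 → 23 °C; HCl (1.0 equiv, 2 M in Et2O), 0 °C; filter, distil
Reagents that add atoms: none
Why: Borate alkylation, in which the allylic Grignard reagent adds once to B(OiPr)3 at low temperature and anhydrous HCl then strips one isopropoxide from ate complex 3 to release the distillable, magnesium-free boronate; no stereocentre is formed.

Step 2
Reactants: 4 diisopropyl (2-methylallyl)boronate; 5 methyl (E)-4-oxopent-2-enoate
Product: 7 methyl (S,E)-4-hydroxy-4,6-dimethylhepta-2,6-dienoate, via diisopropyl borate ester 6 (not isolated)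
Conditions: 4 (1.5 equiv), (S)-3,3'-Br2-BINOL (15 mol%), PhCF3/PhMe 3:1, −35 °C, 24 h; H2O
Reagents that add atoms: none
Why: Chiral-diol-catalysed asymmetric allylboration of a ketone, in which exchange of an isopropoxide for the binaphthol gives a more Lewis-acidic chiral boronate that adds strictly 1,2 through a closed Zimmerman–Traxler chair (flat alkenyl arm equatorial, methyl axial), so that Si-face delivery sets C4 as S while the uncatalysed reaction is negligible at −35 °C.

Step 3 (key step)
Reactants: 7 methyl (S,E)-4-hydroxy-4,6-dimethylhepta-2,6-dienoate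
Product: 11 (4aS,7aS)-3-methoxy-3,4a-dimethyltetrahydro-3H-furo[3,2-c][1,2]dioxin-6-one (both C6 ketal epimers), via carbonyl oxide 8 (not isolated), via hydroperoxyketal 9 (not isolated), via dioxane hydroxy ester 10 (not isolated)
Conditions: O3 (1.0 equiv, Sudan Red 7B end point), CH2Cl2/MeOH 4:1, −78 °C; Ar purge; Cs2CO3 (0.2 equiv), −78 → 0 °C, 2 h; AcOH (0.4 equiv), concentrate
Reagents that add atoms: ozone [O-][O+]=O; methanol CO
Why: Proposed new method: the electron-rich 1,1-disubstituted alkene is ozonised far faster than the enoate, Criegee cleavage puts carbonyl oxide 8 on the more substituted carbon and methanol traps it as hydroperoxyketal 9 (known ozonolysis-in-methanol entry to hydroperoxyketals), catalytic carbonate then starts a 6-exo-trig peroxy-Michael addition through a chair with C4-Me equatorial, C4-OH axial and the enoate equatorial (closest known type: base-catalysed cyclisation of hydroperoxyketals onto enoates to give 3-alkoxy-1,2-dioxanes), and the axial tertiary alkoxide of 10 lactonises onto the adjacent equatorial acetate arm; C3 is set as S from C4 because the Michael step is reversible (E1cB) and the cis-fused lactone is the thermodynamic sink, and the C6 ketal epimers are inconsequential.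

Step 4
Reactants: 12 3-methylbut-2-enal (prenal)
Product: 13 (E)-trimethyl[(3-methylbuta-1,3-dien-1-yl)oxy]silane
Conditions: Me3SiOTf (1.1 equiv), Et3N (1.5 equiv), Et2O, 0 °C, 1 h; pentane extraction, distil
Reagents that add atoms: trimethylsilyl triflate C[Si](C)(C)OS(=O)(=O)C(F)(F)F
Why: Soft enolisation, in which O-silylation of the enal acidifies the γ-methyl group and Et3N removes a γ-proton to give the linear silyl dienol ether; no stereocentre is formed and the enol-ether geometry is erased in step 5.

Step 5
Reactants: 11 bicyclic methoxy peroxyketal lactone; 13 silyl dienol ether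
Product: 15 (E)-4-[(3R,4aS,7aS)-3,4a-dimethyl-6-oxotetrahydro-3H-furo[3,2-c][1,2]dioxin-3-yl]-3-methylbut-2-enal, via peroxycarbenium triflate 14 (not isolated)
Conditions: 13 (1.8 equiv), Me3SiOTf (0.2 equiv), CH2Cl2, −78 °C, 1 h; 0.5 M aq. HCl/THF, 0 °C, 15 min
Reagents that add atoms: none
Why: Proposed new method: Me3SiOTf ionises the exocyclic methoxy group (endocyclic ionisation is reversible because the leaving peroxide stays tethered) to peroxycarbenium ion 14, which is captured at the unhindered γ-terminus of the s-trans dienol ether to give the (E)-enal and regenerate the silyl triflate, attack being axial on the half-chair with C4-O pseudoaxial and C4-Me pseudoequatorial, that is anti to the methyl and syn to the lactone oxygen, which sets C6 as R (closest known types: Hosomi–Sakurai and Mukaiyama additions to peroxycarbenium ions from 3-alkoxy-1,2-dioxolanes and 1,2-dioxanes, and γ-selective vinylogous Mukaiyama additions of silyl dienol ethers to acetals).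

Step 6
Reactants: 16 6-bromohex-1-ene; 17 sodium 1-phenyl-1H-tetrazole-5-thiolate
Product: 18 5-(hex-5-en-1-ylsulfanyl)-1-phenyl-1H-tetrazole
Conditions: EtOH, 60 °C, 3 h; aqueous wash
Reagents that add atoms: none
Why: SN2 S-alkylation of a soft thiolate by a primary bromide, with the bromide salt washed out so that it cannot be oxidised to an alkene-brominating species in step 7; no stereocentre is formed.

Step 7
Reactants: 18 5-(hex-5-en-1-ylsulfanyl)-1-phenyl-1H-tetrazole
Product: 19 5-(hex-5-en-1-ylsulfonyl)-1-phenyl-1H-tetrazole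
Conditions: H2O2 (30% aq., 6 equiv), (NH4)6Mo7O24·4H2O (10 mol%), EtOH, 0 → 23 °C, 14 h
Reagents that add atoms: hydrogen peroxide OO
Why: Molybdate-catalysed sulfide-to-sulfone oxidation, in which the peroxomolybdate oxidises sulfur twice but leaves the unactivated terminal alkene untouched.

Step 8
Reactants: 19 5-(hex-5-en-1-ylsulfonyl)-1-phenyl-1H-tetrazole; 20 styrene
Product: 21 1-phenyl-5-{[(E)-6-phenylhex-5-en-1-yl]sulfonyl}-1H-tetrazole
Conditions: 20 (3 equiv), second-generation Grubbs catalyst RuCl2(=CHPh)(PCy3)(H2IMes) (2 mol%), CH2Cl2, 40 °C, 6 h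
Reagents that add atoms: none
Why: Olefin cross-metathesis of a terminal alkene with styrene, driven by loss of ethene and giving the conjugated (E)-styrene under thermodynamic control, which sets C15=C16.

Step 9
Reactants: 15 bicyclic enal; 21 styrenyl phenyltetrazolyl sulfone
Product: 23 plakortolide H, via potassium sulfonyl carbanion 22 (not isolated)
Conditions: 21 (1.2 equiv), KN(SiMe3)2 (1.15 equiv), DME, −78 °C, 20 min; add 15, −78 → 0 °C; aq. NH4Cl
Reagents that add atoms: none
Why: Julia–Kocienski olefination, in which premetalated 22 adds 1,2 to the enal at −78 °C faster than it deprotonates, and Smiles rearrangement followed by anti-elimination of SO2 and tetrazolate gives the (E)-C10=C11 bond, leaving C3, C4, C6 and the O–O bond untouched.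

## Compound list

1 | 2-methylallylmagnesium chloride | C=C(C)C[Mg]Cl | starting material
2 | triisopropyl borate | CC(C)OB(OC(C)C)OC(C)C | starting material
3 | chloromagnesium triisopropoxy(2-methylallyl)borate | C=C(C)C[B-](OC(C)C)(OC(C)C)OC(C)C.[Mg+]Cl | intermediate
4 | diisopropyl (2-methylallyl)boronate | C=C(C)CB(OC(C)C)OC(C)C | intermediate
5 | methyl (E)-4-oxopent-2-enoate | CC(=O)/C=C/C(=O)OC | starting material
6 | diisopropyl borate ester of 7 | C=C(C)C[C@](C)(OB(OC(C)C)OC(C)C)/C=C/C(=O)OC | intermediate
7 | methyl (S,E)-4-hydroxy-4,6-dimethylhepta-2,6-dienoate | C=C(C)C[C@](C)(O)/C=C/C(=O)OC | intermediate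
8 | C6 carbonyl oxide of methyl (S,E)-4-hydroxy-4-methyl-6-oxohept-2-enoate | CC(=[O+][O-])C[C@](C)(O)/C=C/C(=O)OC | intermediate
9 | methyl (4S,E)-6-hydroperoxy-4-hydroxy-6-methoxy-4-methylhept-2-enoate (C6 epimers) | COC(C)(OO)C[C@](C)(O)/C=C/C(=O)OC | intermediate
10 | methyl 2-[(3S,4S)-4-hydroxy-6-methoxy-4,6-dimethyl-1,2-dioxan-3-yl]acetate (C6 epimers) | COC1(C)C[C@](C)(O)[C@H](CC(=O)OC)OO1 | intermediate
11 | (4aS,7aS)-3-methoxy-3,4a-dimethyltetrahydro-3H-furo[3,2-c][1,2]dioxin-6-one (C6 epimers) | COC1(C)C[C@]2(C)OC(=O)C[C@@H]2OO1 | intermediate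
12 | 3-methylbut-2-enal | CC(C)=CC=O | starting material
13 | (E)-trimethyl[(3-methylbuta-1,3-dien-1-yl)oxy]silane | C=C(C)/C=C/O[Si](C)(C)C | intermediate
14 | bicyclic C6 peroxycarbenium triflate | CC1C[C@]2(C)OC(=O)C[C@@H]2O[O+]=1.[O-]S(=O)(=O)C(F)(F)F | intermediate
15 | (E)-4-[(3R,4aS,7aS)-3,4a-dimethyl-6-oxotetrahydro-3H-furo[3,2-c][1,2]dioxin-3-yl]-3-methylbut-2-enal | C/C(=C\C=O)C[C@]1(C)C[C@]2(C)OC(=O)C[C@@H]2OO1 | intermediate
16 | 6-bromohex-1-ene | C=CCCCCBr | starting material
17 | sodium 1-phenyl-1H-tetrazole-5-thiolate | [Na+].[S-]c1nnnn1-c1ccccc1 | starting material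
18 | 5-(hex-5-en-1-ylsulfanyl)-1-phenyl-1H-tetrazole | C=CCCCCSc1nnnn1-c1ccccc1 | intermediate
19 | 5-(hex-5-en-1-ylsulfonyl)-1-phenyl-1H-tetrazole | C=CCCCCS(=O)(=O)c1nnnn1-c1ccccc1 | intermediate
20 | styrene | C=Cc1ccccc1 | starting material
21 | 1-phenyl-5-{[(E)-6-phenylhex-5-en-1-yl]sulfonyl}-1H-tetrazole | O=S(=O)(CCCC/C=C/c1ccccc1)c1nnnn1-c1ccccc1 | intermediate
22 | potassium α-sulfonyl carbanion of 21 | [K+].[CH-](CCC/C=C/c1ccccc1)S(=O)(=O)c1nnnn1-c1ccccc1 | intermediate
23 | plakortolide H, (3R,4aS,7aS)-3,4a-dimethyl-3-[(2E,4E,9E)-2-methyl-10-phenyldeca-2,4,9-trien-1-yl]tetrahydro-3H-furo[3,2-c][1,2]dioxin-6-one | C/C(=C\C=C\CCC/C=C/c1ccccc1)C[C@]1(C)C[C@]2(C)OC(=O)C[C@@H]2OO1 | target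

## Step count and risks

Total steps: 9. Longest linear sequence: 5 (steps 1, 2, 3, 5, 9). The side chain takes 4 steps (6, 7, 8, 9).

**Step 3.**
- Risks: part of the primary ozonide may cleave the other way, to ketone plus formaldehyde oxide. Carbonate may also cause retro-Michael or Kornblum–DeLaMare loss before the lactone closes.
- Fallback: it sets out from 7 and comes back at 11. The peroxide is introduced by acid-catalysed perketalisation instead of Criegee trapping.
- Ozonolysis of 7 in CH2Cl2 with Me2S work-up gives methyl (S,E)-4-hydroxy-4-methyl-6-oxohept-2-enoate F1.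
- Urea·H2O2 and Sc(OTf)3 (5 mol%) in MeOH convert the ketone of F1 into hydroperoxyketal 9.
- Et2NH in CF3CH2OH, added to the same flask, then closes the dioxane and the lactone through 10 to give 11.

**Step 5.**
- Risks: fragmentation of the ketal instead of clean exocyclic ionisation, α- rather than γ-attack of the dienol ether, E/Z leakage at C8=C9, and only modest facial selectivity at C6.
- Fallback: it sets out from 11 and comes back at 15. It uses the best-precedented nucleophile class for peroxycarbenium ions and builds the enal afterwards.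
- SnCl4-mediated Hosomi–Sakurai reaction of 11 with (2-methylallyl)trimethylsilane (CH2Cl2, −78 °C) gives (3R,4aS,7aS)-3,4a-dimethyl-3-(2-methylallyl)tetrahydro-3H-furo[3,2-c][1,2]dioxin-6-one F2.
- Cross-metathesis of F2 with crotonaldehyde gives enal 15. The catalyst is the second-generation Hoveyda–Grubbs catalyst RuCl2(=CH-C6H4-2-OiPr)(H2IMes), 10 mol%, in CH2Cl2 at 40 °C.

**Step 9.**
- Risks: enal 15 is a vinylogous β-peroxy carbonyl compound, so γ-deprotonation at C7 would expel the peroxide. The lactone C2–H can trigger E1cB ring opening. E/Z selectivity with an enal partner may be only moderate.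
- Fallback: it sets out from 11 and comes back at 23. It avoids any carbonyl group or carbanion next to the peroxide by making the C9–C10 bond through cross-coupling.
- NiCl2(dppp)-catalysed Kumada coupling of bis(trimethylsilyl)methylmagnesium chloride with 2-bromopropene gives 2-methyl-3,3-bis(trimethylsilyl)prop-1-ene F3.
- SnCl4-mediated Hosomi–Sakurai reaction of 11 with F3 gives (3R,4aS,7aS)-3,4a-dimethyl-3-[(E)-2-methyl-3-(trimethylsilyl)allyl]tetrahydro-3H-furo[3,2-c][1,2]dioxin-6-one F4, with the C8=C9 geometry fixed as E.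
- Iododesilylation of F4 with N-iodosuccinimide in MeCN proceeds with retention to (3R,4aS,7aS)-3-[(E)-3-iodo-2-methylallyl]-3,4a-dimethyltetrahydro-3H-furo[3,2-c][1,2]dioxin-6-one F5.
- Separately, Horner–Wadsworth–Emmons reaction of hex-5-ynal with diethyl benzylphosphonate (NaH, THF) gives (E)-hept-1-en-6-yn-1-ylbenzene F6.
- Cp2ZrHCl-catalysed hydroboration of F6 with pinacolborane gives 4,4,5,5-tetramethyl-2-[(1E,6E)-7-phenylhepta-1,6-dien-1-yl]-1,3,2-dioxaborolane F7.
- Suzuki–Miyaura coupling of F5 with F7 (Pd(dppf)Cl2, K3PO4, THF/H2O, 23 °C) gives 23. Dialkyl peroxides tolerate zerovalent palladium at this temperature.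

## Further compounds

F1 | step 3 | methyl (S,E)-4-hydroxy-4-methyl-6-oxohept-2-enoate | CC(=O)C[C@](C)(O)/C=C/C(=O)OC
F2 | step 5 | (3R,4aS,7aS)-3,4a-dimethyl-3-(2-methylallyl)tetrahydro-3H-furo[3,2-c][1,2]dioxin-6-one | C=C(C)C[C@]1(C)C[C@]2(C)OC(=O)C[C@@H]2OO1
F3 | step 9 | 2-methyl-3,3-bis(trimethylsilyl)prop-1-ene | C=C(C)C([Si](C)(C)C)[Si](C)(C)C
F4 | step 9 | (3R,4aS,7aS)-3,4a-dimethyl-3-[(E)-2-methyl-3-(trimethylsilyl)allyl]tetrahydro-3H-furo[3,2-c][1,2]dioxin-6-one | C/C(=C\[Si](C)(C)C)C[C@]1(C)C[C@]2(C)OC(=O)C[C@@H]2OO1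
F5 | step 9 | (3R,4aS,7aS)-3-[(E)-3-iodo-2-methylallyl]-3,4a-dimethyltetrahydro-3H-furo[3,2-c][1,2]dioxin-6-one | C/C(=C\I)C[C@]1(C)C[C@]2(C)OC(=O)C[C@@H]2OO1
F6 | step 9 | (E)-hept-1-en-6-yn-1-ylbenzene | C#CCCC/C=C/c1ccccc1
F7 | step 9 | 4,4,5,5-tetramethyl-2-[(1E,6E)-7-phenylhepta-1,6-dien-1-yl]-1,3,2-dioxaborolane | CC1(C)OB(/C=C/CCC/C=C/c2ccccc2)OC1(C)C
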